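**Retrosynthetic overview**

1. Target 16 ⇐ 15 by unmasking the aryl ketone from its 1,3-dithiane; 15 ⇐ lactol 10 + arylboronic acid 11 by forming the bond between C2 of the oxolane and the ipso carbon of its 3,4,5-trimethoxyphenyl group.
2. Enabling feature: C2 of the oxolane is bonded to ring oxygen O1, so without its aryl it is a lactol (oxocarbenium) carbon, and the oxygen of the C3 hydroxymethyl group lies 1,3 to C2 on the ring face the aryl occupies (2,3-cis). Boron can bridge these two oxygens in a temporary 1,3,2-dioxaborinane ring and hand its aryl group to C2 from that face.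
3. Lactol 10 ⇐ lactone 9 ⇐ 6 by reductive removal of the menthyloxy auxiliary; 6 ⇐ three-component tandem Michael addition/aldol of dithiane 2, butenolide 3 and formaldehyde, which sets C4 and then C3 (3,4-trans).
4. Ring order: dithiane (step 1); the oxolane ring is the butenolide ring of 3, opened and reclosed as the lactone in step 3; the dioxaborinane is made and cleaved within step 5; the dithiane is removed in step 6.

Key step: step 5

Assumption: (5R)-5-(l-menthyloxy)furan-2(5H)-one (l-menthyl = (1R,2S,5R)-2-isopropyl-5-methylcyclohexyl) is taken as a purchasable chiral building block, and monomeric formaldehyde is generated by cracking paraformaldehyde.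

**Route**

Step 1
Reactants: 1 3,4,5-trimethoxybenzaldehyde
Product: 2 2-(3,4,5-trimethoxyphenyl)-1,3-dithiane
Conditions: HS(CH2)3SH, BF3·OEt2 (cat.), CH2Cl2, 0 → 23 °C
Reagents that add atoms: propane-1,3-dithiol, SCCCS
Why: Lewis-acid-catalysed dithioacetalisation turns the aldehyde into the 1,3-dithiane that serves as a Corey–Seebach aroyl anion equivalent and later as the ketone mask; no stereocentre is involved.

Step 2
Reactants: 2 2-(3,4,5-trimethoxyphenyl)-1,3-dithiane; 3 (5R)-5-(l-menthyloxy)furan-2(5H)-one
Product: 6 (3S,4R,5R)-3-(hydroxymethyl)-5-(l-menthyloxy)-4-[2-(3,4,5-trimethoxyphenyl)-1,3-dithian-2-yl]oxolan-2-one, via 2-lithio-1,3-dithiane 4 (not isolated), via lithium lactone enolate 5 (not isolated)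
Conditions: n-BuLi, THF, −78 → −20 °C; 3, −78 °C; CH2O (monomeric, THF solution), −78 → −40 °C; aq. NH4Cl
Reagents that add atoms: formaldehyde, C=O
Why: Corey–Seebach lithiation gives the 2-lithio-dithiane, which should add in Michael fashion to the γ-alkoxybutenolide on the face anti to the menthyloxy group (sets C4), and the lactone enolate so formed should undergo aldol addition to formaldehyde anti to the new bulky C4 substituent (sets C3, trans), a tandem conjugate addition–enolate trapping of the kind established for this butenolide.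

Step 3
Reactants: 6 (3S,4R,5R)-3-(hydroxymethyl)-5-(l-menthyloxy)-4-[2-(3,4,5-trimethoxyphenyl)-1,3-dithian-2-yl]oxolan-2-one
Product: 9 (3S,4R)-3-(hydroxymethyl)-4-[2-(3,4,5-trimethoxyphenyl)-1,3-dithian-2-yl]oxolan-2-one, via aldehyde carboxylate 7 (not isolated), via dihydroxy carboxylate 8 (not isolated)
Conditions: NaBH4, KOH, EtOH/H2O, 0 → 23 °C; then 2 M HCl, 23 °C
Reagents that add atoms: potassium hydroxide, [K+].[OH-] (its oxygen can exchange into the carboxyl group that relactonises)
Why: Saponification of the acylal-type pseudo-ester should expel menthol and unveil an aldehyde that borohydride reduces at once, and acidification relactonises the γ-hydroxy acid onto the original carboxyl, so the auxiliary-bearing carbon becomes the ring CH2 while C3 and C4 are untouched (reductive removal of a γ-alkoxy auxiliary).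

Step 4
Reactants: 9 (3S,4R)-3-(hydroxymethyl)-4-[2-(3,4,5-trimethoxyphenyl)-1,3-dithian-2-yl]oxolan-2-one
Product: 10 (3S,4R)-3-(hydroxymethyl)-4-[2-(3,4,5-trimethoxyphenyl)-1,3-dithian-2-yl]oxolan-2-ol (both anomers)
Conditions: DIBAL-H (2.2 equiv), CH2Cl2, −78 °C; aq. Rochelle salt
Reagents that add atoms: none
Why: DIBAL-H reduction of a γ-lactone at −78 °C should stop at the lactol because the tetrahedral aluminium alkoxide survives until work-up; the free hydroxyl only consumes one equivalent of hydride, the dithiane is inert and the new anomeric centre is erased in the next step.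

Step 5
Reactants: 10 (3S,4R)-3-(hydroxymethyl)-4-[2-(3,4,5-trimethoxyphenyl)-1,3-dithian-2-yl]oxolan-2-ol; 11 (3,4,5-trimethoxyphenyl)boronic acid
Product: 15 [(2S,3S,4R)-2-(3,4,5-trimethoxyphenyl)-4-[2-(3,4,5-trimethoxyphenyl)-1,3-dithian-2-yl]oxolan-3-yl]methanol, via cyclic arylboronate 12 (not isolated), via oxocarbenium borate zwitterion 13 (not isolated), via primary borate ester 14 (not isolated)
Conditions: 11 (1.5 equiv), CH2Cl2/HFIP (4:1), 23 °C; then BF3·OEt2 (10 mol %), −20 → 23 °C; aq. NaHCO3
Reagents that add atoms: none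
Why: Proposed new method: the boronic acid should condense with the 1,3-related anomeric and primary hydroxyls of the lactol to the cis-fused 1,3,2-dioxaborinane 12, acid in HFIP should then break the anomeric C–O bond while boron takes up hydroxide, leaving the oxolan-2-ylium ion 13 whose C3 arm carries a tetracoordinate aryl borate, and the aryl group should migrate from boron to C2 through a six-membered chair-like transition state (B, O, CH2, C3, C2, ipso-C) to give borate ester 14, hydrolysed on work-up. The closest known reaction types are the Petasis borono-Mannich reaction, hydroxyl-directed boronate additions to cyclic N-acyliminium ions and Lewis-acid-promoted additions of aryl boron reagents to cyclic oxocarbenium ions. No ring of the target is closed: the only ring formed is the temporary six-membered dioxaborinane (two B–O condensations), and it is opened again by the ionisation and the final hydrolysis. The new stereocentre C2 is set by the tether, because the aryl can only reach the face that carries the C3 CH2O–B arm, which gives the 2,3-cis and hence 2,4-trans arrangement; inside attack on the envelope that holds the C3 and C4 groups pseudo-equatorial and the bulk of the dithiane on the opposite face point the same way, so an untethered transfer should converge on the same isomer. The step needs ipso selectivity on the arene and cis facial selectivity at C2: the C–B bond of the borate, para to the 4-methoxy group, is the nucleophilic site (free 1,2,3-trimethoxybenzene would react at C4 instead) and the short tether secures the face, while the dithiane keeps the 1,4-dicarbonyl (furan-forming) and β-alkoxy-ketone pathways closed during ionisation.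

Step 6
Reactants: 15 [(2S,3S,4R)-2-(3,4,5-trimethoxyphenyl)-4-[2-(3,4,5-trimethoxyphenyl)-1,3-dithian-2-yl]oxolan-3-yl]methanol
Product: 16 [(3R,4S,5S)-4-(hydroxymethyl)-5-(3,4,5-trimethoxyphenyl)oxolan-3-yl](3,4,5-trimethoxyphenyl)methanone
Conditions: MeI (excess), CaCO3, MeCN/H2O (9:1), 40 °C
Reagents that add atoms: water, O
Why: S-Methylation should turn the dithiane into a leaving group and water hydrolyses the resulting thionium ion to the aryl ketone (alkylative dithiane cleavage) under buffered, non-oxidising conditions that spare the electron-rich arenes and the acid-labile cis-2-aryl ether, the α-stereocentre C4 already being in its more stable trans arrangement.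

**Compound list**

1 | 3,4,5-trimethoxybenzaldehyde | COc1cc(C=O)cc(OC)c1OC | starting material
2 | 2-(3,4,5-trimethoxyphenyl)-1,3-dithiane | COc1cc(C2SCCCS2)cc(OC)c1OC | intermediate
3 | (5R)-5-[(1R,2S,5R)-2-isopropyl-5-methylcyclohexyl]oxyfuran-2(5H)-one | O=C1C=C[C@H](O[C@@H]2C[C@H](C)CC[C@H]2C(C)C)O1 | starting material
4 | 2-lithio-2-(3,4,5-trimethoxyphenyl)-1,3-dithiane (not isolated) | [Li]C1(SCCCS1)c1cc(OC)c(OC)c(OC)c1 | intermediate
5 | lithium enolate of (4R,5R)-5-(l-menthyloxy)-4-[2-(3,4,5-trimethoxyphenyl)-1,3-dithian-2-yl]oxolan-2-one (not isolated) | COc1cc(C2(SCCCS2)[C@H]3[C@H](O[C@@H]4C[C@H](C)CC[C@H]4C(C)C)OC(O[Li])=C3)cc(OC)c1OC | intermediate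
6 | (3S,4R,5R)-3-(hydroxymethyl)-5-(l-menthyloxy)-4-[2-(3,4,5-trimethoxyphenyl)-1,3-dithian-2-yl]oxolan-2-one | COc1cc(C2(SCCCS2)[C@H]3[C@H](O[C@@H]4C[C@H](C)CC[C@H]4C(C)C)OC(=O)[C@@H]3CO)cc(OC)c1OC | intermediate
7 | potassium (2S,3R)-2-(hydroxymethyl)-4-oxo-3-[2-(3,4,5-trimethoxyphenyl)-1,3-dithian-2-yl]butanoate (not isolated) | [K+].[O-]C(=O)[C@H](CO)[C@H](C=O)C1(SCCCS1)c1cc(OC)c(OC)c(OC)c1 | intermediate
8 | potassium (2S,3R)-4-hydroxy-2-(hydroxymethyl)-3-[2-(3,4,5-trimethoxyphenyl)-1,3-dithian-2-yl]butanoate (not isolated) | [K+].[O-]C(=O)[C@H](CO)[C@H](CO)C1(SCCCS1)c1cc(OC)c(OC)c(OC)c1 | intermediate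
9 | (3S,4R)-3-(hydroxymethyl)-4-[2-(3,4,5-trimethoxyphenyl)-1,3-dithian-2-yl]oxolan-2-one | COc1cc(C2(SCCCS2)[C@H]3COC(=O)[C@@H]3CO)cc(OC)c1OC | intermediate
10 | (3S,4R)-3-(hydroxymethyl)-4-[2-(3,4,5-trimethoxyphenyl)-1,3-dithian-2-yl]oxolan-2-ol (both anomers) | COc1cc(C2(SCCCS2)[C@H]3COC(O)[C@@H]3CO)cc(OC)c1OC | intermediate
11 | (3,4,5-trimethoxyphenyl)boronic acid | COc1cc(B(O)O)cc(OC)c1OC | starting material
12 | cis-fused cyclic arylboronate of 10: 1,3,2-dioxaborinane spanning the anomeric oxygen on C2 and the C3 hydroxymethyl oxygen, boron bearing 3,4,5-trimethoxyphenyl (not isolated) | COc1cc(C2(SCCCS2)[C@H]3CO[C@@H]4OB(c5cc(OC)c(OC)c(OC)c5)OC[C@H]34)cc(OC)c1OC | intermediate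
13 | (3S,4R)-oxolan-2-ylium ion whose C3 CH2O arm carries the aryl(dihydroxy)borate (zwitterion, not isolated) | COc1cc(C2(SCCCS2)[C@H]3C[O+]=C[C@@H]3CO[B-](O)(O)c4cc(OC)c(OC)c(OC)c4)cc(OC)c1OC | intermediate
14 | borate monoester of 15 at the primary oxygen (not isolated) | COc1cc(C2(SCCCS2)[C@H]3CO[C@H](c4cc(OC)c(OC)c(OC)c4)[C@@H]3COB(O)O)cc(OC)c1OC | intermediate
15 | [(2S,3S,4R)-2-(3,4,5-trimethoxyphenyl)-4-[2-(3,4,5-trimethoxyphenyl)-1,3-dithian-2-yl]oxolan-3-yl]methanol | COc1cc(C2(SCCCS2)[C@H]3CO[C@H](c4cc(OC)c(OC)c(OC)c4)[C@@H]3CO)cc(OC)c1OC | intermediate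
16 | [(3R,4S,5S)-4-(hydroxymethyl)-5-(3,4,5-trimethoxyphenyl)oxolan-3-yl](3,4,5-trimethoxyphenyl)methanone | COc1cc(C(=O)[C@H]2CO[C@H](c3cc(OC)c(OC)c(OC)c3)[C@@H]2CO)cc(OC)c1OC | target

**Totals**

Total step count: 6. Longest linear sequence: 6 steps, from 3,4,5-trimethoxybenzaldehyde 1; butenolide 3 and boronic acid 11 enter as purchased materials.

**Steps most likely to fail**

1. Step 5 (proposed new method). The oxocarbenium ion may form without aryl transfer following: protodeboronation of the electron-rich boronic acid, loss of the C3 proton to an enol ether with erosion of C3, or intermolecular O-glycosylation. After transfer, acid could ionise the benzylic C2–O bond and epimerise C2.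
 Fallback: lactol 10 is treated with benzenesulfinic acid and CaCl2 in CH2Cl2 to give the sulfone [(3S,4R)-2-(benzenesulfonyl)-4-[2-(3,4,5-trimethoxyphenyl)-1,3-dithian-2-yl]oxolan-3-yl]methanol F1. F1 is then exposed in THF at 23 °C to the arylzinc reagent made from (3,4,5-trimethoxyphenyl)magnesium bromide and ZnBr2. This is the established substitution of 2-sulfonyl cyclic ethers by arylzinc reagents through the oxocarbenium ion; inside attack and the zinc alkoxide on the C3 arm should again favour the 2,3-cis product. The fallback returns to the route at 15.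

2. Step 2. Trapping of the hindered enolate by formaldehyde may be inefficient: oligomerisation of formaldehyde, proton transfer to the enolate, double hydroxymethylation, or retro-Michael loss of the dithiane on warming.
 Fallback: starting from 2 and 3 through enolate 5, the enolate is alkylated instead with 2-(trimethylsilyl)ethoxymethyl chloride in THF/DMPU to give (3S,4R,5R)-5-(l-menthyloxy)-3-{[2-(trimethylsilyl)ethoxy]methyl}-4-[2-(3,4,5-trimethoxyphenyl)-1,3-dithian-2-yl]oxolan-2-one F2. The auxiliary is removed under the conditions of step 3 to give (3S,4R)-3-{[2-(trimethylsilyl)ethoxy]methyl}-4-[2-(3,4,5-trimethoxyphenyl)-1,3-dithian-2-yl]oxolan-2-one F3. BF3·OEt2 in CH2Cl2 at 0 °C then cleaves the 2-(trimethylsilyl)ethyl ether, returning to the route at 9.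

3. Step 6. S-Methylation of the hindered dithiane may be sluggish, and prolonged warming may epimerise C4 or open the β-alkoxy ketone by retro-oxa-Michael elimination.
 Fallback: 15 is subjected to oxidative methanolysis with PhI(OCOCF3)2 in MeOH at −20 °C to give the dimethyl ketal [(2S,3S,4R)-4-[dimethoxy(3,4,5-trimethoxyphenyl)methyl]-2-(3,4,5-trimethoxyphenyl)oxolan-3-yl]methanol F4. F4 is hydrolysed with PPTS in wet acetone at 23 °C, returning to the route at 16.

**Further compounds**

F1 | step 5 | [(3S,4R)-2-(benzenesulfonyl)-4-[2-(3,4,5-trimethoxyphenyl)-1,3-dithian-2-yl]oxolan-3-yl]methanol (anomeric mixture) | COc1cc(C2(SCCCS2)[C@H]3COC(S(=O)(=O)c4ccccc4)[C@@H]3CO)cc(OC)c1OC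
F2 | step 2 | (3S,4R,5R)-5-(l-menthyloxy)-3-{[2-(trimethylsilyl)ethoxy]methyl}-4-[2-(3,4,5-trimethoxyphenyl)-1,3-dithian-2-yl]oxolan-2-one | COc1cc(C2(SCCCS2)[C@H]3[C@H](O[C@@H]4C[C@H](C)CC[C@H]4C(C)C)OC(=O)[C@@H]3COCC[Si](C)(C)C)cc(OC)c1OC
F3 | step 2 | (3S,4R)-3-{[2-(trimethylsilyl)ethoxy]methyl}-4-[2-(3,4,5-trimethoxyphenyl)-1,3-dithian-2-yl]oxolan-2-one | COc1cc(C2(SCCCS2)[C@H]3COC(=O)[C@@H]3COCC[Si](C)(C)C)cc(OC)c1OC
F4 | step 6 | [(2S,3S,4R)-4-[dimethoxy(3,4,5-trimethoxyphenyl)methyl]-2-(3,4,5-trimethoxyphenyl)oxolan-3-yl]methanol | COc1cc(C(OC)(OC)[C@H]2CO[C@H](c3cc(OC)c(OC)c(OC)c3)[C@@H]2CO)cc(OC)c1OC
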